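**Retrosynthetic overview**
1. Target 24 ⇐ MOM removal ⇐ 23; the C2–CH2 bond of the furanone is cut: enantioselective phase-transfer C-benzylation of the furanone C–H acid 21 (20 of the 34 heavy atoms) with benzylic bromide 10 (14 atoms), as the penultimate step.
2. 21 ⇐ O-methylation of isotetronic acid 20 ⇐ aldol–lactonisation of aryl pyruvate 17 with methyl glyoxylate 18 (butenolide ring); 17 ⇐ catechol via MOM ether, bromide, Cu-catalysed Grignard opening of methyl glycidate, oxidation.
3. 10 ⇐ diol 9 ⇐ LiAlH4 on epoxy ester 8 ⇐ Jacobsen epoxidation of chromene ester 7 (sets 3R) ⇐ bromochromene 4 + ClCO2Me ⇐ 4-bromophenol + 3-chloro-3-methylbut-1-yne (Claisen, pyran ring).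
4. Ring order: the benzopyran (branch A) and the butenolide (branch B) are built separately; no ring is formed after the coupling.

**Assumptions**
- The sense of induction in step 13 is taken as (S,S)-catalyst → (2S)-product. This is unproven for this nucleophile and must be checked on the first run; if it is reversed, the (R,R)-antipode is used with no other change.
- The benzylation in step 13 is assumed to occur at the ester-bearing carbon (C2) rather than at C4 or oxygen; this is not precedented for this exact dienolate (see risks).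
- Methyl chloroformate, methyl glycidate and methyl glyoxylate supply skeletal carbon and are numbered as starting materials.

**Route**

Step 1
Reactants: 1 4-bromophenol; 2 3-chloro-3-methylbut-1-yne
Product: 3 1-bromo-4-[(2-methylbut-3-yn-2-yl)oxy]benzene
Conditions: DBU, CuCl2·2H2O (0.1 mol %), MeCN, 0 °C
Reagents that add atoms: none
Why: Copper-catalysed O-propargylation of the phenol by the tertiary propargylic chloride (Williamson-type etherification) gives the hindered aryl 1,1-dimethylpropargyl ether without C-alkylation.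

Step 2
Reactants: 3 1-bromo-4-[(2-methylbut-3-yn-2-yl)oxy]benzene
Product: 4 6-bromo-2,2-dimethyl-2H-chromene
Conditions: PhNEt2, 190 °C
Reagents that add atoms: none
Why: Aryl propargyl ether Claisen rearrangement, 1,5-H shift and oxa-6π electrocyclisation close the pyran ring, and the para-bromine leaves two equivalent ortho positions so only one chromene can form.

Step 3
Reactants: 4 6-bromo-2,2-dimethyl-2H-chromene; 5 methyl chloroformate
Product: 7 methyl 2,2-dimethyl-2H-chromene-6-carboxylate, via aryllithium 6 (not isolated)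
Conditions: n-BuLi, THF, –78 °C; then cannulate into 5 (3 equiv), THF, –78 °C → rt
Reagents that add atoms: none
Why: Bromine–lithium exchange is fast at –78 °C and inverse addition of the aryllithium to excess chloroformate gives the ester without over-addition (halogen–metal exchange/acylation).

Step 4
Reactants: 7 methyl 2,2-dimethyl-2H-chromene-6-carboxylate
Product: 8 methyl (3R,4R)-3,4-epoxy-2,2-dimethylchromane-6-carboxylate
Conditions: (R,R)-Jacobsen Mn(salen)Cl (3 mol %), 4-phenylpyridine N-oxide (0.2 equiv), aq NaOCl (pH 11.3), CH2Cl2, 0 °C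
Reagents that add atoms: sodium hypochlorite, [Na+].[O-]Cl
Why: Jacobsen–Katsuki epoxidation is at its best with electron-poor 2,2-dimethylchromenes, and the (R,R)-catalyst delivers oxygen to the face that gives the (3R,4R)-epoxide (typically ≥95% ee), which sets the carbinol centre.

Step 5
Reactants: 8 methyl (3R,4R)-3,4-epoxy-2,2-dimethylchromane-6-carboxylate
Product: 9 (3R)-6-(hydroxymethyl)-2,2-dimethylchroman-3-ol
Conditions: LiAlH4, THF, 0 °C → rt; Rochelle-salt work-up; recrystallise to raise ee
Reagents that add atoms: none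
Why: Hydride reduces the ester to the benzylic alcohol and opens the epoxide by SN2 attack at benzylic C4 (C3 is neopentyl-like), so the C3–O bond is never broken and the (3R) configuration is retained (hydride reduction with regioselective epoxide opening).

Step 6
Reactants: 9 (3R)-6-(hydroxymethyl)-2,2-dimethylchroman-3-ol
Product: 10 (3R)-6-(bromomethyl)-2,2-dimethylchroman-3-ol
Conditions: CBr4 (1.1 equiv), PPh3 (1.1 equiv), CH2Cl2, –20 → 0 °C; short silica plug, use at once
Reagents that add atoms: carbon tetrabromide, BrC(Br)(Br)Br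
Why: In the Appel reaction the primary benzylic alcohol is displaced readily, whereas the secondary alcohol next to the quaternary carbon cannot undergo SN2 displacement, so it is left free and its configuration untouched.

Step 7
Reactants: 11 catechol
Product: 12 1,2-bis(methoxymethoxy)benzene
Conditions: MOMCl (2.5 equiv), i-Pr2NEt (3 equiv), CH2Cl2, 0 °C → rt
Reagents that add atoms: chloromethyl methyl ether, COCCl
Why: Double O-alkylation gives acetal protection of both phenols that is stable to organometallics and base and is removed by mild acid at the end.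

Step 8
Reactants: 12 1,2-bis(methoxymethoxy)benzene
Product: 13 4-bromo-1,2-bis(methoxymethoxy)benzene
Conditions: NBS (1.05 equiv), MeCN, 0 °C → rt, dark
Reagents that add atoms: N-bromosuccinimide, O=C1CCC(=O)N1Br
Why: Electrophilic aromatic bromination goes para to an alkoxy group at the only unhindered activated position, and the neutral conditions spare the MOM acetals.

Step 9
Reactants: 13 4-bromo-1,2-bis(methoxymethoxy)benzene; 14 methyl oxirane-2-carboxylate (racemic methyl glycidate)
Product: 16 methyl 3-[3,4-bis(methoxymethoxy)phenyl]-2-hydroxypropanoate (racemic), via Grignard reagent 15 (not isolated)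
Conditions: Mg, THF, 45 °C; then CuI (10 mol %), 14, THF, –40 → –20 °C; aq NH4Cl
Reagents that add atoms: none
Why: The copper-catalysed Grignard reagent opens the glycidate at its terminal CH2 faster than it adds to the ester (cuprate epoxide opening), giving the aryl-lactate skeleton; the carbinol centre is racemic because it is oxidised away in step 10.

Step 10
Reactants: 16 methyl 3-[3,4-bis(methoxymethoxy)phenyl]-2-hydroxypropanoate
Product: 17 methyl 3-[3,4-bis(methoxymethoxy)phenyl]-2-oxopropanoate (keto/Z-enol mixture)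
Conditions: Dess–Martin periodinane (1.1 equiv), CH2Cl2, 0 °C → rt
Reagents that add atoms: none
Why: Dess–Martin oxidation converts the α-hydroxy ester to the α-keto ester under near-neutral conditions that the MOM ethers tolerate; the product is used promptly because aryl-pyruvate enols are air-sensitive.

Step 11
Reactants: 17 methyl 3-[3,4-bis(methoxymethoxy)phenyl]-2-oxopropanoate; 18 methyl glyoxylate
Product: 20 methyl 3-[3,4-bis(methoxymethoxy)phenyl]-4-hydroxy-5-oxo-2,5-dihydrofuran-2-carboxylate (racemic), via aldol adduct 19 (not isolated)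
Conditions: 18 (1.5 equiv, freshly cracked), Et3N (1.2 equiv), CH2Cl2, 0 °C → rt, slow addition of 17; aq NaH2PO4
Reagents that add atoms: none
Why: The pyruvate enolate adds through its benzylic carbon to the non-enolisable, highly electrophilic aldehyde (cross-aldol), then the new hydroxyl closes onto the α-keto ester carbonyl with loss of methanol and enolises to the isotetronic acid; C2 is racemic on purpose because it is erased in step 13.

Step 12
Reactants: 20 methyl 3-[3,4-bis(methoxymethoxy)phenyl]-4-hydroxy-5-oxo-2,5-dihydrofuran-2-carboxylate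
Product: 21 methyl 3-[3,4-bis(methoxymethoxy)phenyl]-4-methoxy-5-oxo-2,5-dihydrofuran-2-carboxylate (racemic)
Conditions: TMSCHN2 (1.3 equiv), MeOH–toluene (1:4), 0 °C → rt
Reagents that add atoms: (trimethylsilyl)diazomethane, C[Si](C)(C)C=[N+]=[N-]
Why: Diazoalkane methylation needs no base and so alkylates only the acidic enol oxygen and not the acidic C2–H carbon.

Step 13
Reactants: 10 (3R)-6-(bromomethyl)-2,2-dimethylchroman-3-ol; 21 methyl 3-[3,4-bis(methoxymethoxy)phenyl]-4-methoxy-5-oxo-2,5-dihydrofuran-2-carboxylate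
Product: 23 methyl (2S)-3-[3,4-bis(methoxymethoxy)phenyl]-2-{[(3R)-3-hydroxy-2,2-dimethylchroman-6-yl]methyl}-4-methoxy-5-oxo-2,5-dihydrofuran-2-carboxylate, via cesium furanolate 22 (not isolated)
Conditions: (S,S)-3,4,5-trifluorophenyl-NAS bromide (Maruoka catalyst, 3 mol %), Cs2CO3 (powdered, 1.5 equiv), 10 (1.2 equiv), toluene, –20 → 0 °C
Reagents that add atoms: none
Why: Carbonate deprotonates the doubly activated C2–H to the planar furanolate, which ion-pairs with the C2-symmetric chiral ammonium cation in toluene, so SN2 attack on the p-alkoxybenzyl bromide occurs at the ester-bearing carbon from the unshielded face and sets the (2S) quaternary centre (asymmetric phase-transfer alkylation); the (3R)-carbinol is untouched and makes any minor C2 epimer a separable diastereomer.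

Step 14
Reactants: 23 methyl (2S)-3-[3,4-bis(methoxymethoxy)phenyl]-2-{[(3R)-3-hydroxy-2,2-dimethylchroman-6-yl]methyl}-4-methoxy-5-oxo-2,5-dihydrofuran-2-carboxylate
Product: 24 methyl (2S)-3-(3,4-dihydroxyphenyl)-2-{[(3R)-3-hydroxy-2,2-dimethylchroman-6-yl]methyl}-4-methoxy-5-oxo-2,5-dihydrofuran-2-carboxylate
Conditions: HCl (2 M in MeOH), degassed, 40 °C
Reagents that add atoms: none
Why: Acid-catalysed acetal exchange with methanol removes both MOM groups as dimethoxymethane, and the quaternary C2 centre, the methyl ester (degenerate exchange in MeOH), the captodative enol ether and the chromanol are stable to these conditions.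

**Compound list**
1 | 4-bromophenol | Oc1ccc(Br)cc1 | starting material
2 | 3-chloro-3-methylbut-1-yne | C#CC(C)(C)Cl | starting material
3 | 1-bromo-4-[(2-methylbut-3-yn-2-yl)oxy]benzene | C#CC(C)(C)Oc1ccc(Br)cc1 | intermediate
4 | 6-bromo-2,2-dimethyl-2H-chromene | CC1(C)C=Cc2cc(Br)ccc2O1 | intermediate
5 | methyl chloroformate | COC(=O)Cl | starting material
6 | (2,2-dimethyl-2H-chromen-6-yl)lithium | [Li]c1ccc2OC(C)(C)C=Cc2c1 | intermediate
7 | methyl 2,2-dimethyl-2H-chromene-6-carboxylate | COC(=O)c1ccc2OC(C)(C)C=Cc2c1 | intermediate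
8 | methyl (3R,4R)-3,4-epoxy-2,2-dimethylchromane-6-carboxylate | COC(=O)c1ccc2c(c1)[C@H]1O[C@H]1C(C)(C)O2 | intermediate
9 | (3R)-6-(hydroxymethyl)-2,2-dimethylchroman-3-ol | OCc1ccc2c(c1)C[C@@H](O)C(C)(C)O2 | intermediate
10 | (3R)-6-(bromomethyl)-2,2-dimethylchroman-3-ol | BrCc1ccc2c(c1)C[C@@H](O)C(C)(C)O2 | intermediate
11 | catechol | Oc1ccccc1O | starting material
12 | 1,2-bis(methoxymethoxy)benzene | COCOc1ccccc1OCOC | intermediate
13 | 4-bromo-1,2-bis(methoxymethoxy)benzene | COCOc1ccc(Br)cc1OCOC | intermediate
14 | methyl oxirane-2-carboxylate (racemic methyl glycidate) | COC(=O)C1CO1 | starting material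
15 | [3,4-bis(methoxymethoxy)phenyl]magnesium bromide | COCOc1ccc([Mg]Br)cc1OCOC | intermediate
16 | methyl 3-[3,4-bis(methoxymethoxy)phenyl]-2-hydroxypropanoate (racemic) | COC(=O)C(O)Cc1ccc(OCOC)c(OCOC)c1 | intermediate
17 | methyl 3-[3,4-bis(methoxymethoxy)phenyl]-2-oxopropanoate | COC(=O)C(=O)Cc1ccc(OCOC)c(OCOC)c1 | intermediate
18 | methyl glyoxylate | COC(=O)C=O | starting material
19 | dimethyl 3-[3,4-bis(methoxymethoxy)phenyl]-2-hydroxy-4-oxopentanedioate (diastereomer mixture) | COC(=O)C(O)C(C(=O)C(=O)OC)c1ccc(OCOC)c(OCOC)c1 | intermediate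
20 | methyl 3-[3,4-bis(methoxymethoxy)phenyl]-4-hydroxy-5-oxo-2,5-dihydrofuran-2-carboxylate (racemic) | COC(=O)C1OC(=O)C(O)=C1c1ccc(OCOC)c(OCOC)c1 | intermediate
21 | methyl 3-[3,4-bis(methoxymethoxy)phenyl]-4-methoxy-5-oxo-2,5-dihydrofuran-2-carboxylate (racemic) | COC(=O)C1OC(=O)C(OC)=C1c1ccc(OCOC)c(OCOC)c1 | intermediate
22 | cesium 4-[3,4-bis(methoxymethoxy)phenyl]-3-methoxy-5-(methoxycarbonyl)furan-2-olate | [Cs+].COC(=O)c1oc([O-])c(OC)c1-c1ccc(OCOC)c(OCOC)c1 | intermediate
23 | methyl (2S)-3-[3,4-bis(methoxymethoxy)phenyl]-2-{[(3R)-3-hydroxy-2,2-dimethylchroman-6-yl]methyl}-4-methoxy-5-oxo-2,5-dihydrofuran-2-carboxylate | COC(=O)[C@@]1(Cc2ccc3c(c2)C[C@@H](O)C(C)(C)O3)OC(=O)C(OC)=C1c1ccc(OCOC)c(OCOC)c1 | intermediate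
24 | methyl (2S)-3-(3,4-dihydroxyphenyl)-2-{[(3R)-3-hydroxy-2,2-dimethylchroman-6-yl]methyl}-4-methoxy-5-oxo-2,5-dihydrofuran-2-carboxylate | COC(=O)[C@@]1(Cc2ccc3c(c2)C[C@@H](O)C(C)(C)O3)OC(=O)C(OC)=C1c1ccc(O)c(O)c1 | target

**Totals**
Total step count: 14 (branch A: steps 1–6; branch B: steps 7–12; coupling step 13; deprotection step 14).
Longest linear sequence: 8 steps (1–6, 13, 14; the other branch, 7–12, 13, 14, is also 8).

**Three steps most likely to fail, with fallbacks**

Step 13 (coupling). The furanolate is ambident (C2, C4, O), and the facial selectivity of an ion-pair benzylation on this nucleophile is unproven. The fallback replaces SN2 alkylation by palladium-catalysed asymmetric benzylation through an η3-benzyl–palladium electrophile. It sets out from diol 9: selective phosphorylation of the primary benzylic hydroxyl (ClP(O)(OEt)2, pyridine, CH2Cl2, –20 °C) gives diethyl [(3R)-3-hydroxy-2,2-dimethylchroman-6-yl]methyl phosphate F1. F1 and 21 with CpPd(allyl) (5 mol %), a DACH-phenyl Trost bisphosphine (antipode chosen for the 2S epimer), Et3N and t-BuOH in dioxane at rt give the C-benzylated product, and the route is rejoined at 23.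

Step 11 (aldol–lactonisation). Under amine base the pyruvate 17 can self-condense (it is both donor and acceptor), and glyoxylate can oligomerise. The fallback removes the acceptor role of the pyruvate by a Mukaiyama aldol. It sets out from 17: TMSCl and Et3N in CH2Cl2 give methyl (Z)-3-[3,4-bis(methoxymethoxy)phenyl]-2-[(trimethylsilyl)oxy]prop-2-enoate F2. Cu(OTf)2 (10 mol %) then promotes addition of F2 to 18 in CH2Cl2 at –40 °C to give dimethyl 3-[3,4-bis(methoxymethoxy)phenyl]-2-oxo-4-[(trimethylsilyl)oxy]pentanedioate F3. Aqueous citric acid work-up desilylates F3 to 19, which lactonises, and the route is rejoined at 20.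

Step 6 (bromide formation). The p-alkoxybenzyl bromide 10 is solvolytically labile and carries a free hydroxyl, so it may oligomerise or give a poor mass balance. The fallback is protect-first and sets out from 9. TBSOTf and 2,6-lutidine give (3R)-3-[(tert-butyldimethylsilyl)oxy]-6-{[(tert-butyldimethylsilyl)oxy]methyl}-2,2-dimethylchromane F4. Ph3PBr2 (CH2Cl2, 0 °C) converts only the primary benzylic silyl ether directly into (3R)-6-(bromomethyl)-3-[(tert-butyldimethylsilyl)oxy]-2,2-dimethylchromane F5. F5 is coupled with 21 under the step 13 conditions to give methyl (2S)-3-[3,4-bis(methoxymethoxy)phenyl]-2-{[(3R)-3-[(tert-butyldimethylsilyl)oxy]-2,2-dimethylchroman-6-yl]methyl}-4-methoxy-5-oxo-2,5-dihydrofuran-2-carboxylate F6. The step 14 conditions (HCl/MeOH, 40 °C) remove the silyl ether together with the MOM groups, and the route is rejoined at 24.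

**Further compounds**
F1 | step 13 | diethyl [(3R)-3-hydroxy-2,2-dimethylchroman-6-yl]methyl phosphate | CCOP(=O)(OCC)OCc1ccc2c(c1)C[C@@H](O)C(C)(C)O2
F2 | step 11 | methyl (Z)-3-[3,4-bis(methoxymethoxy)phenyl]-2-[(trimethylsilyl)oxy]prop-2-enoate | COC(=O)/C(O[Si](C)(C)C)=C/c1ccc(OCOC)c(OCOC)c1
F3 | step 11 | dimethyl 3-[3,4-bis(methoxymethoxy)phenyl]-2-oxo-4-[(trimethylsilyl)oxy]pentanedioate | COC(=O)C(O[Si](C)(C)C)C(C(=O)C(=O)OC)c1ccc(OCOC)c(OCOC)c1
F4 | step 6 | (3R)-3-[(tert-butyldimethylsilyl)oxy]-6-{[(tert-butyldimethylsilyl)oxy]methyl}-2,2-dimethylchromane | CC(C)(C)[Si](C)(C)OCc1ccc2c(c1)C[C@@H](O[Si](C)(C)C(C)(C)C)C(C)(C)O2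
F5 | step 6 | (3R)-6-(bromomethyl)-3-[(tert-butyldimethylsilyl)oxy]-2,2-dimethylchromane | BrCc1ccc2c(c1)C[C@@H](O[Si](C)(C)C(C)(C)C)C(C)(C)O2
F6 | step 6 | methyl (2S)-3-[3,4-bis(methoxymethoxy)phenyl]-2-{[(3R)-3-[(tert-butyldimethylsilyl)oxy]-2,2-dimethylchroman-6-yl]methyl}-4-methoxy-5-oxo-2,5-dihydrofuran-2-carboxylate | COC(=O)[C@@]1(Cc2ccc3c(c2)C[C@@H](O[Si](C)(C)C(C)(C)C)C(C)(C)O3)OC(=O)C(OC)=C1c1ccc(OCOC)c(OCOC)c1
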